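**Retrosynthetic overview**
- The target comes from acid release of the enone from a dimethyl ketal, after hydride opening of a syn-epoxy alcohol; the tertiary C–O bond and the cis-diol come from an OH-directed epoxidation.
- The epoxy alcohol comes from CBS reduction of a 2-alkyl para-quinone monoketal (sets C4), itself made by oxidative dearomatisation of a 2-alkylphenol.
- Key disconnection: the ring C5–C1′ bond, made on the flat arene by a nickel-catalysed radical cross-electrophile coupling of 2-bromophenol with the C17 alkyl iodide.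
- The C17 iodide comes from a (Z)-1,8-diene, from an enyne, from propyne + 1-bromoheptane + 7-bromohept-1-ene (dianion double alkylation, Lindlar for the Z-olefin).
- Rings: the carbocycle is carried in from 2-bromophenol and is never closed; the only ring formed is a transient oxirane, closed late and opened in the last step.

Assumption: the SMILES is read as the cis-diol (4R,5S)-4,5-dihydroxy-5-[(8Z)-heptadec-8-en-1-yl]cyclohex-2-en-1-one, and propyne, 1-bromoheptane, 7-bromohept-1-ene and 2-bromophenol are taken as commercial.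

**Route**

Step 1
Reactants: 1 propyne; 2 1-bromoheptane; 3 7-bromohept-1-ene
Product: 6 heptadec-1-en-8-yne, via 1,3-dilithiopropyne 4 (not isolated), via dec-1-ynyllithium 5 (not isolated)
Conditions: n-BuLi (2.1 equiv), TMEDA, THF/hexane, −78 → 0 °C; 2, −78 °C → rt; then 3, DMPU, rt → 45 °C
Reagents that add atoms: none
Why: Propyne-dianion alkylation followed by acetylide alkylation: the sp3 carbanion of 4 is the more nucleophilic site and takes 2 first, and the remaining lithium acetylide 5 is alkylated by the primary bromide 3 once DMPU is added, so the whole C17 chain is assembled in one flask.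

Step 2
Reactants: 6 heptadec-1-en-8-yne
Product: 7 (8Z)-heptadeca-1,8-diene
Conditions: H2 (1 atm, stopped at 1.0 equiv), Pd/CaCO3 poisoned with Pb(OAc)2 (Lindlar catalyst), quinoline, hexane, rt
Reagents that add atoms: none
Why: Lindlar semihydrogenation: syn delivery of hydrogen to the internal alkyne on the poisoned palladium surface gives the Z-olefin, and the alkyne is consumed well before the terminal alkene when uptake is stopped at one equivalent.

Step 3
Reactants: 7 (8Z)-heptadeca-1,8-diene
Product: 9 (8Z)-1-iodoheptadec-8-ene, via alkylborane 8 (not isolated)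
Conditions: 9-BBN, THF, 0 °C → rt; then NaOMe, I2, MeOH, 0 °C
Reagents that add atoms: iodine, II (9-borabicyclo[3.3.1]nonane, B1C2CCCC1CCC2, adds atoms to 8 only)
Why: Brown hydroboration–iodination: 9-BBN adds anti-Markovnikov to the terminal olefin far faster than to the internal Z-olefin, and methoxide-induced iodinolysis of the borate transfers the primary alkyl group to iodine without moving the Z-olefin.

Step 4 (key step)
Reactants: 9 (8Z)-1-iodoheptadec-8-ene; 10 2-bromophenol
Product: 11 2-[(8Z)-heptadec-8-en-1-yl]phenol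
Conditions: NiI2 (10 mol %), 4,4′-di-tert-butyl-2,2′-bipyridine (10 mol %), pyridine (10 mol %), NaI (25 mol %), Zn dust (2 equiv), DMPU, 60 °C
Reagents that add atoms: none
Why: Nickel-catalysed reductive cross-electrophile coupling (radical chain): monovalent nickel abstracts iodine from 9, the primary alkyl radical is captured by the arylnickel bromide (divalent nickel) formed from 10, and reductive elimination makes the C5–C1′ bond; the remote Z-olefin cannot cyclise onto the radical, and the free phenol O–H is expected to be tolerated under these zinc/DMPU conditions.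

Step 5
Reactants: 11 2-[(8Z)-heptadec-8-en-1-yl]phenol
Product: 13 2-[(8Z)-heptadec-8-en-1-yl]-4,4-dimethoxycyclohexa-2,5-dien-1-one, via methoxyphenol 12 (not isolated)
Conditions: PhI(OAc)2 (2.2 equiv), MeOH, 0 °C → rt
Reagents that add atoms: methanol, CO
Why: Hypervalent-iodine oxidative dearomatisation of a para-unsubstituted phenol: two successive oxidations with methanol trapping at the free para position give the para-quinone monoketal, which keeps the carbonyl next to the alkyl-bearing carbon and masks the future enone carbonyl, while the isolated Z-olefin is inert to PhI(OAc)2 in methanol.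

Step 6
Reactants: 13 2-[(8Z)-heptadec-8-en-1-yl]-4,4-dimethoxycyclohexa-2,5-dien-1-one
Product: 14 (1R)-2-[(8Z)-heptadec-8-en-1-yl]-4,4-dimethoxycyclohexa-2,5-dien-1-ol
Conditions: (S)-2-methyl-CBS-oxazaborolidine (20 mol %), catecholborane, toluene, −78 °C; Et3N-buffered work-up
Reagents that add atoms: none
Why: Corey–Bakshi–Shibata reduction: 1,2-hydride delivery to the cross-conjugated dienone, with the alkyl-substituted vinyl arm acting as the large group, sets the secondary carbinol (C4 of the target) as R, and catecholborane at −78 °C does not hydroborate the chain olefin.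

Step 7
Reactants: 14 (1R)-2-[(8Z)-heptadec-8-en-1-yl]-4,4-dimethoxycyclohexa-2,5-dien-1-ol
Product: 15 (1R,2R,6R)-1-[(8Z)-heptadec-8-en-1-yl]-5,5-dimethoxy-7-oxabicyclo[4.1.0]hept-3-en-2-ol (oxirane oxygen cis to the 2-OH)
Conditions: VO(acac)2 (5 mol %), t-BuOOH (in decane), CH2Cl2, 0 °C
Reagents that add atoms: tert-butyl hydroperoxide, CC(C)(C)OO
Why: Hydroxyl-directed vanadium-catalysed epoxidation: the vanadate ester of the ring alcohol delivers oxygen to the more electron-rich trisubstituted allylic olefin on the face of the OH group, which sets the tertiary C–O bond (C5 of the target, S) cis to the carbinol oxygen and leaves the unfunctionalised chain olefin untouched.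

Step 8
Reactants: 15 (1R,2R,6R)-1-[(8Z)-heptadec-8-en-1-yl]-5,5-dimethoxy-7-oxabicyclo[4.1.0]hept-3-en-2-ol
Product: 17 (4R,5S)-4,5-dihydroxy-5-[(8Z)-heptadec-8-en-1-yl]cyclohex-2-en-1-one, via diol ketal 16 (not isolated)
Conditions: LiAlH4, THF, 0 °C → rt; aq. NaOH work-up; then oxalic acid (cat.), wet THF, 0 °C
Reagents that add atoms: water, O
Why: Hydride opening of an epoxide followed by ketal hydrolysis: hydride attacks by SN2 at the only non-quaternary oxirane carbon, so the tertiary C–O bond keeps its configuration and the cis-diol is retained, and mild aqueous acid then unmasks the enone without dehydrating the β-hydroxy ketone.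

**Compound list**
1 | propyne | CC#C | starting material
2 | 1-bromoheptane | CCCCCCCBr | starting material
3 | 7-bromohept-1-ene | C=CCCCCCBr | starting material
4 | 1,3-dilithiopropyne | [Li]CC#C[Li] | intermediate
5 | dec-1-ynyllithium | [Li]C#CCCCCCCCC | intermediate
6 | heptadec-1-en-8-yne | C=CCCCCCC#CCCCCCCCC | intermediate
7 | (8Z)-heptadeca-1,8-diene | C=CCCCCC/C=C\CCCCCCCC | intermediate
8 | 9-[(8Z)-heptadec-8-en-1-yl]-9-borabicyclo[3.3.1]nonane | CCCCCCCC/C=C\CCCCCCCB1C2CCCC1CCC2 | intermediate
9 | (8Z)-1-iodoheptadec-8-ene | CCCCCCCC/C=C\CCCCCCCI | intermediate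
10 | 2-bromophenol | Oc1ccccc1Br | starting material
11 | 2-[(8Z)-heptadec-8-en-1-yl]phenol | CCCCCCCC/C=C\CCCCCCCc1ccccc1O | intermediate
12 | 2-[(8Z)-heptadec-8-en-1-yl]-4-methoxyphenol | CCCCCCCC/C=C\CCCCCCCc1cc(OC)ccc1O | intermediate
13 | 2-[(8Z)-heptadec-8-en-1-yl]-4,4-dimethoxycyclohexa-2,5-dien-1-one | CCCCCCCC/C=C\CCCCCCCC1=CC(OC)(OC)C=CC1=O | intermediate
14 | (1R)-2-[(8Z)-heptadec-8-en-1-yl]-4,4-dimethoxycyclohexa-2,5-dien-1-ol | CCCCCCCC/C=C\CCCCCCCC1=CC(OC)(OC)C=C[C@H]1O | intermediate
15 | (1R,2R,6R)-1-[(8Z)-heptadec-8-en-1-yl]-5,5-dimethoxy-7-oxabicyclo[4.1.0]hept-3-en-2-ol | CCCCCCCC/C=C\CCCCCCC[C@]12O[C@H]1C(OC)(OC)C=C[C@H]2O | intermediate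
16 | (1S,2R)-1-[(8Z)-heptadec-8-en-1-yl]-5,5-dimethoxycyclohex-3-ene-1,2-diol (cis-diol) | CCCCCCCC/C=C\CCCCCCC[C@]1(O)CC(OC)(OC)C=C[C@H]1O | intermediate
17 | (4R,5S)-4,5-dihydroxy-5-[(8Z)-heptadec-8-en-1-yl]cyclohex-2-en-1-one | CCCCCCCC/C=C\CCCCCCC[C@]1(O)CC(=O)C=C[C@H]1O | target

**Step count and risks**

Total step count: 8. Longest linear sequence: 8 steps (propyne to 17; 2-bromophenol enters at step 4).

The three steps most likely to fail:

Step 4. The free ortho-bromophenol may be hydrodehalogenated or may slow the nickel cycle. The fallback sets out from 9: zinc dust and LiCl in THF insert into the C–I bond to give (8Z)-heptadec-8-en-1-ylzinc iodide F1. F1 is joined to 10 by a polar Negishi coupling (Pd(OAc)2, SPhos, THF, 25 °C, a system that tolerates the phenol O–H) and comes back to the route at 11.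

Step 6. Face discrimination between the two vinyl arms may be modest, and the bis-allylic alcohol is acid-labile. The fallback sets out from 13: Luche reduction (NaBH4, CeCl3·7H2O, MeOH, −78 °C) gives racemic 2-[(8Z)-heptadec-8-en-1-yl]-4,4-dimethoxycyclohexa-2,5-dien-1-ol F2. Lipase kinetic resolution (Candida antarctica lipase B, vinyl acetate, hexane) is expected by Kazlauskas' rule to acetylate the R enantiomer to (1R)-2-[(8Z)-heptadec-8-en-1-yl]-4,4-dimethoxycyclohexa-2,5-dien-1-yl acetate F3. It leaves (1S)-2-[(8Z)-heptadec-8-en-1-yl]-4,4-dimethoxycyclohexa-2,5-dien-1-ol F4, which is discarded or re-oxidised to 13 with MnO2. Methanolysis of F3 (K2CO3, MeOH, 0 °C) comes back to the route at 14.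

Step 8. Hydride must attack a CH flanked by the ketal carbon, and the product is acid-sensitive. The fallback sets out from 15: mild ketal hydrolysis (oxalic acid on wet silica, CH2Cl2, 0 °C) gives the epoxy enone (1R,5R,6R)-5-hydroxy-6-[(8Z)-heptadec-8-en-1-yl]-7-oxabicyclo[4.1.0]hept-3-en-2-one F5. SmI2 (2.2 equiv, THF/MeOH, −78 °C) then cleaves the oxirane C–O bond alpha to the ketone through the samarium ketyl radical, leaves the tertiary C–O bond untouched, and comes back to the route at 17.

Further compounds
F1 | step 4 | (8Z)-heptadec-8-en-1-ylzinc iodide | CCCCCCCC/C=C\CCCCCCC[Zn]I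
F2 | step 6 | racemic 2-[(8Z)-heptadec-8-en-1-yl]-4,4-dimethoxycyclohexa-2,5-dien-1-ol | CCCCCCCC/C=C\CCCCCCCC1=CC(OC)(OC)C=CC1O
F3 | step 6 | (1R)-2-[(8Z)-heptadec-8-en-1-yl]-4,4-dimethoxycyclohexa-2,5-dien-1-yl acetate | CCCCCCCC/C=C\CCCCCCCC1=CC(OC)(OC)C=C[C@H]1OC(C)=O
F4 | step 6 | (1S)-2-[(8Z)-heptadec-8-en-1-yl]-4,4-dimethoxycyclohexa-2,5-dien-1-ol | CCCCCCCC/C=C\CCCCCCCC1=CC(OC)(OC)C=C[C@@H]1O
F5 | step 8 | (1R,5R,6R)-5-hydroxy-6-[(8Z)-heptadec-8-en-1-yl]-7-oxabicyclo[4.1.0]hept-3-en-2-one | CCCCCCCC/C=C\CCCCCCC[C@]12O[C@H]1C(=O)C=C[C@H]2O
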